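## Retrosynthetic overview

1. Target 24 ⇐ C12 epimerisation of the cis-lactone keto-lactam 23 ⇐ oxidative scission of the C1–C9a bond of the 1-hydroxy pentacyclic amine 20. Rings B and C open into the nine-membered keto-lactam at the bond cleaved in the proposed biogenesis from tuberostemonine-type bases; the C1 hydroxyl is the latent ketone.
2. 20 ⇐ azepane ring A by intramolecular N-alkylation; C10 ethyl by radical addition to an iodolactone; lactone D by iodolactonisation of a Claisen amide.
3. Claisen amide ⇐ Luche reduction and C9 alkylation of the cis-hydroindolenone 8, every reagent entering on the convex face.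
4. 8 ⇐ phenol oxidation and aza-Michael closure of ring C onto the tyrosine carbocycle (future ring B); lactone E ⇐ Barbier allylation and hydrogenation on N-Boc-L-tyrosinal.
5. Ring order: lactone E, ring C, lactone D, ring A, nine-membered ring.

Assumption: atom labels follow tuberostemonine numbering (N4; C1–C3 and C9a in pyrrolidine ring C; C5–C9 in azepane ring A; C9–C12 with C1 and C9a in carbocycle B; C13–C15 in fused lactone D; C16–C17 ethyl; C18–C22 in pendant lactone E).

## Route

Step 1
Reactants: 1 N-Boc-L-tyrosine methyl ester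
Product: 2 N-Boc-L-tyrosinal
Conditions: i-Bu2AlH (3.3 equiv), CH2Cl2, −78 °C; MeOH, then Rochelle salt
Reagents that add atoms: none
Why: Low-temperature partial reduction of the ester stops at the aluminium hemiacetal and gives the α-amino aldehyde with C3 (S) untouched.

Step 2
Reactants: 2 N-Boc-L-tyrosinal; 3 ethyl 2-(bromomethyl)acrylate
Product: 5 α-methylene lactone (18S), via hydroxy ester 4 (not isolated)
Conditions: Zn, THF/sat. aq NH4Cl, rt; then PPTS, PhMe, 60 °C
Reagents that add atoms: ethyl 2-(bromomethyl)acrylate (3), C=C(CBr)C(=O)OCC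
Why: Zinc Barbier allylation adds to the aldehyde under Cram-chelate control through the carbamate N–H to give the syn amino alcohol (18S), which lactonises to the α-methylene-γ-butyrolactone.

Step 3
Reactants: 5 α-methylene lactone
Product: 6 cis-methyl lactone E phenol (18S,20S)
Conditions: H2 (1 atm), 10% Pd/C, EtOAc, rt
Reagents that add atoms: none
Why: Heterogeneous hydrogenation delivers H2 to the exocyclic alkene from the face opposite the C18 substituent, setting the cis 20S methyl.

Step 4
Reactants: 6 cis-methyl lactone E phenol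
Product: 8 cis-hydroindolenone (2S,3aR,7aR), via p-quinol 7 (not isolated)
Conditions: PhI(OAc)2, MeCN/H2O (3:1), 0 °C; then DBU, rt
Reagents that add atoms: water, O
Why: Hypervalent-iodine oxidative dearomatisation with water capture gives the p-quinol, and the base-mediated intramolecular aza-Michael addition then desymmetrises the dienone with the C3 substituent on the convex face (the preference known for N-acyl tyrosine derivatives), creating C1 and C9a of the cis-fused rings B and C.

Step 5
Reactants: 8 cis-hydroindolenone; 9 1-chloro-4-iodobutane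
Product: 10 C9-(4-chlorobutyl) enone
Conditions: LiN(SiMe3)2 (2.2 equiv), THF/DMPU, −78 °C; then 9, −78 to −30 °C; sat. aq NH4Cl
Reagents that add atoms: 1-chloro-4-iodobutane (9), ClCCCCI
Why: Kinetic α′-deprotonation (the γ-position is blocked by quaternary C1) gives the alkoxide/cross-conjugated enolate dianion, and enolate alkylation by the iodide terminus on the convex face, anti to the vicinal N-Boc group, sets C9 with C8 trans to N4.

Step 6
Reactants: 10 C9-(4-chlorobutyl) enone
Product: 11 allylic alcohol (6R in indole numbering)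
Conditions: NaBH4, CeCl3·7H2O, MeOH, −40 °C
Reagents that add atoms: none
Why: Luche 1,2-reduction with axial hydride delivery from the convex face gives the equatorial C10 alcohol trans to the C9 chain.

Step 7
Reactants: 11 allylic alcohol; 12 N,N-dimethylpropanamide dimethyl acetal
Product: 14 Claisen amide (12R,13S), via ketene N,O-acetal 13 (not isolated)
Conditions: 12 (5 equiv), PhMe, 110 °C, sealed tube
Reagents that add atoms: N,N-dimethylpropanamide dimethyl acetal (12), CCC(OC)(OC)N(C)C
Why: Eschenmoser–Claisen [3,3] rearrangement through the less hindered secondary allylic alcohol transfers the propanamide unit suprafacially to C12 on the face of the C10–O bond, and the (Z)-ketene N,O-acetal in a chair transition state places the C13 methyl anti to C1 (13S).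

Step 8
Reactants: 14 Claisen amide
Product: 15 iodolactone
Conditions: I2, THF/H2O (2:1), rt
Reagents that add atoms: iodine, II; water, O
Why: Iodolactonisation of the tertiary amide: convex-face iodonium formation and 5-exo attack of the amide oxygen at C11 from the face of the C12 side chain give cis-fused lactone D (O11 trans to the C10 iodide), and hydrolysis of the iminium ether releases dimethylamine.

Step 9
Reactants: 15 iodolactone; 16 phenyl vinyl sulfone
Product: 17 C10-(2-phenylsulfonylethyl) lactone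
Conditions: Bu3SnH, AIBN (cat.), 16 (5 equiv), PhH, 80 °C, syringe pump
Reagents that add atoms: phenyl vinyl sulfone (16), C=CS(=O)(=O)c1ccccc1
Why: Tin-mediated Giese addition: the C10 radical is trapped on the convex face, away from lactone D, N4 and C13, so C16 enters with retention, cis to C8 and trans to O11, while the primary chloride is inert to the stannyl radical.

Step 10
Reactants: 17 C10-(2-phenylsulfonylethyl) lactone
Product: 18 C10-ethyl N-Boc chloride
Conditions: 6% Na/Hg, Na2HPO4, MeOH/THF, −20 °C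
Reagents that add atoms: none
Why: Reductive desulfonylation with sodium amalgam removes the phenylsulfonyl group and leaves the ethyl group without touching any stereocentre.

Step 11
Reactants: 18 C10-ethyl N-Boc chloride
Product: 20 1-hydroxy pentacyclic amine, via ammonium salt 19 (not isolated)
Conditions: TFA/CH2Cl2 (1:4), 0 °C; concentrate; then K2CO3, NaI (cat.), MeCN, 70 °C
Reagents that add atoms: none
Why: Acidolysis of the Boc group followed by Finkelstein-assisted intramolecular N-alkylation (7-exo-tet) closes azepane ring A trans-fused to ring B; no stereocentre is formed.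

Step 12
Reactants: 20 1-hydroxy pentacyclic amine
Product: 23 cis-lactone keto-lactam, via iminium acetate 21 (not isolated), via carbinolamine 22 (not isolated)
Conditions: PhI(OAc)2 (1.2 equiv), MeCN/pH 7 buffer, 0 °C; then TEMPO (0.2 equiv), PhI(OAc)2 (1.5 equiv), rt
Reagents that add atoms: water, O
Why: Proposed new method: the amine nitrogen is ligated by trivalent iodine and, with the C1–C9a bond antiperiplanar, the β-hydroxyl drives a Grob-type two-electron fragmentation (ketone at C1, iminium at C9a, PhI lost) that merges rings B and C into the nine-membered ring at the biogenetic C1–C9a bond, after which water adds to the iminium and the oxoammonium from TEMPO oxidises the carbinolamine to the lactam; the closest known reactions are the Criegee/periodate-type cleavage of vicinal tertiary amino alcohols, the Potier–Polonovski fragmentation and TEMPO-mediated hemiaminal-to-lactam oxidation; no stereocentre is created.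

Step 13
Reactants: 23 cis-lactone keto-lactam
Product: 24 target
Conditions: DBU (0.2 equiv), CH2Cl2, rt
Reagents that add atoms: none
Why: Base-mediated enolisation epimerises C12, now α to the C1 ketone, from the cis- to the trans-fused lactone D arrangement of the natural keto-lactam (assumed to be the thermodynamic epimer), while C9 and C13 are not acidic enough to move.

## Compound list

1 | N-(tert-butoxycarbonyl)-L-tyrosine methyl ester | Oc1ccc(C[C@@H](C(=O)OC)NC(=O)OC(C)(C)C)cc1 | starting material
2 | N-Boc-L-tyrosinal, tert-butyl N-[(2S)-1-(4-hydroxyphenyl)-3-oxopropan-2-yl]carbamate | Oc1ccc(C[C@@H](C=O)NC(=O)OC(C)(C)C)cc1 | intermediate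
3 | ethyl 2-(bromomethyl)acrylate | C=C(CBr)C(=O)OCC | starting material
4 | ethyl (4S,5S)-5-(Boc-amino)-4-hydroxy-6-(4-hydroxyphenyl)-2-methylidenehexanoate (syn amino alcohol) | Oc1ccc(C[C@@H]([C@@H](O)CC(=C)C(=O)OCC)NC(=O)OC(C)(C)C)cc1 | intermediate (not isolated)
5 | tert-butyl N-[(1S)-2-(4-hydroxyphenyl)-1-[(2S)-4-methylidene-5-oxooxolan-2-yl]ethyl]carbamate | Oc1ccc(C[C@@H]([C@@H]2CC(=C)C(=O)O2)NC(=O)OC(C)(C)C)cc1 | intermediate
6 | tert-butyl N-[(1S)-2-(4-hydroxyphenyl)-1-[(2S,4S)-4-methyl-5-oxooxolan-2-yl]ethyl]carbamate | Oc1ccc(C[C@@H]([C@@H]2C[C@H](C)C(=O)O2)NC(=O)OC(C)(C)C)cc1 | intermediate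
7 | p-quinol, tert-butyl N-[(1S)-2-(1-hydroxy-4-oxocyclohexa-2,5-dien-1-yl)-1-[(2S,4S)-4-methyl-5-oxooxolan-2-yl]ethyl]carbamate | O=C1C=CC(O)(C[C@@H]([C@@H]2C[C@H](C)C(=O)O2)NC(=O)OC(C)(C)C)C=C1 | intermediate (not isolated)
8 | tert-butyl (2S,3aR,7aR)-3a-hydroxy-2-[(2S,4S)-4-methyl-5-oxooxolan-2-yl]-6-oxo-2,3,3a,6,7,7a-hexahydro-1H-indole-1-carboxylate (cis-fused; C1–OH cis to C9a–H; lactone E on the convex face) | O=C1C=C[C@]2(O)C[C@@H]([C@@H]3C[C@H](C)C(=O)O3)N(C(=O)OC(C)(C)C)[C@@H]2C1 | intermediate
9 | 1-chloro-4-iodobutane | ClCCCCI | starting material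
10 | tert-butyl (2S,3aR,7R,7aR)-7-(4-chlorobutyl)-3a-hydroxy-2-[(2S,4S)-4-methyl-5-oxooxolan-2-yl]-6-oxo-2,3,3a,6,7,7a-hexahydro-1H-indole-1-carboxylate (chain trans to N) | O=C1C=C[C@]2(O)C[C@@H]([C@@H]3C[C@H](C)C(=O)O3)N(C(=O)OC(C)(C)C)[C@@H]2[C@H]1CCCCCl | intermediate
11 | tert-butyl (2S,3aR,6R,7R,7aR)-7-(4-chlorobutyl)-3a,6-dihydroxy-2-[(2S,4S)-4-methyl-5-oxooxolan-2-yl]-2,3,3a,6,7,7a-hexahydro-1H-indole-1-carboxylate (6-OH trans to the chain) | O[C@@H]1C=C[C@]2(O)C[C@@H]([C@@H]3C[C@H](C)C(=O)O3)N(C(=O)OC(C)(C)C)[C@@H]2[C@H]1CCCCCl | intermediate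
12 | N,N-dimethylpropanamide dimethyl acetal (1,1-dimethoxy-N,N-dimethylpropan-1-amine) | CCC(OC)(OC)N(C)C | starting material
13 | (Z)-ketene N,O-acetal formed at the C10 oxygen of 11 | C/C=C(\O[C@@H]1C=C[C@]2(O)C[C@@H]([C@@H]3C[C@H](C)C(=O)O3)N(C(=O)OC(C)(C)C)[C@@H]2[C@H]1CCCCCl)N(C)C | intermediate (not isolated)
14 | Claisen amide, N-Boc hydroindole with C10=C11 alkene and C12–CH(CH3)CONMe2 on the concave face (1R,3S,9S,9aR,12R,13S,18S,20S) | CN(C)C(=O)[C@@H](C)[C@H]1C=C[C@H](CCCCCl)[C@H]2N(C(=O)OC(C)(C)C)[C@H]([C@@H]3C[C@H](C)C(=O)O3)C[C@@]12O | intermediate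
15 | iodolactone, cis-fused lactone D with O11 trans to the C10 iodide (1R,3S,9R,9aR,10R,11R,12S,13S,18S,20S) | I[C@H]1[C@@H]2OC(=O)[C@@H](C)[C@@H]2[C@]3(O)C[C@@H]([C@@H]4C[C@H](C)C(=O)O4)N(C(=O)OC(C)(C)C)[C@@H]3[C@H]1CCCCCl | intermediate
16 | phenyl vinyl sulfone | C=CS(=O)(=O)c1ccccc1 | starting material
17 | C10-(2-phenylsulfonylethyl) lactone (1R,3S,9S,9aR,10R,11S,12S,13S,18S,20S) | O=S(=O)(CC[C@H]1[C@@H]2OC(=O)[C@@H](C)[C@@H]2[C@]3(O)C[C@@H]([C@@H]4C[C@H](C)C(=O)O4)N(C(=O)OC(C)(C)C)[C@@H]3[C@H]1CCCCCl)c1ccccc1 | intermediate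
18 | C10-ethyl N-Boc chloride (1R,3S,9S,9aR,10R,11S,12S,13S,18S,20S) | CC[C@H]1[C@@H]2OC(=O)[C@@H](C)[C@@H]2[C@]3(O)C[C@@H]([C@@H]4C[C@H](C)C(=O)O4)N(C(=O)OC(C)(C)C)[C@@H]3[C@H]1CCCCCl | intermediate
19 | secondary ammonium trifluoroacetate of N-deprotected 18 | CC[C@H]1[C@@H]2OC(=O)[C@@H](C)[C@@H]2[C@]3(O)C[C@@H]([C@@H]4C[C@H](C)C(=O)O4)[NH2+][C@@H]3[C@H]1CCCCCl.[O-]C(=O)C(F)(F)F | intermediate (not isolated)
20 | 1-hydroxy pentacyclic amine (1R,3S,9S,9aR,10R,11S,12S,13S,18S,20S): rings B/C cis-fused, ring A trans-fused to ring B, ethyl cis to C8, lactone D cis-fused with O11 trans to ethyl, 13-methyl exo | CC[C@H]1[C@@H]2OC(=O)[C@@H](C)[C@@H]2[C@]3(O)C[C@@H]([C@@H]4C[C@H](C)C(=O)O4)N5CCCC[C@@H]1[C@H]35 | intermediate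
21 | nine-membered keto iminium acetate (C1 ketone, C9a=N4 iminium; 3S,9S,10R,11S,12S,13S,18S,20S) | CC[C@H]1[C@@H]2OC(=O)[C@@H](C)[C@@H]2C(=O)C[C@@H]([C@@H]3C[C@H](C)C(=O)O3)[N+]4=C[C@H]1CCCC4.CC(=O)[O-] | intermediate (not isolated)
22 | 9a-hydroxy keto amine (carbinolamine, both C9a epimers) | CC[C@H]1[C@@H]2OC(=O)[C@@H](C)[C@@H]2C(=O)C[C@@H]([C@@H]3C[C@H](C)C(=O)O3)N4CCCC[C@@H]1C4O | intermediate (not isolated)
23 | cis-lactone keto-lactam (3S,9S,10R,11S,12S,13S,18S,20S; cis-fused lactone D) | CC[C@H]1[C@@H]2OC(=O)[C@@H](C)[C@@H]2C(=O)C[C@@H]([C@@H]2C[C@H](C)C(=O)O2)N2CCCC[C@@H]1C2=O | intermediate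
24 | target (3S,9S,10R,11S,12R,13S,18S,20S) | CC[C@H]1[C@@H]2OC(=O)[C@@H](C)[C@H]2C(=O)C[C@@H]([C@@H]2C[C@H](C)C(=O)O2)N2CCCC[C@@H]1C2=O | target

## Step count and risks

Total steps: 13. Longest linear sequence: 13 (from 1).

The three steps most likely to fail, each with a fallback:

(a) The oxidative fragmentation (step 12). The trivalent iodine reagent may instead oxidise an α-C–H bond of the amine (C3 or C5). The iminium 21 could also epimerise C9 through its enamine or undergo a transannular Mannich reaction with the C12 enol. The fallback moves the C–C scission to the carbamate stage and uses radical instead of two-electron chemistry. It sets out from 18: PhI(OAc)2 and I2 under visible light generate the C1 alkoxy radical, whose β-scission toward the nitrogen-stabilised C9a radical, followed by oxidation and acetate capture, gives the α-acetoxy carbamate F1. TFA removes the Boc group and acetic acid is lost to give the nine-membered cyclic imine F2. NaI and K2CO3 in MeCN then alkylate the imine nitrogen with the chlorobutyl chain to give the iminium chloride F3. Aqueous NaHCO3 with TEMPO and PhI(OAc)2 converts F3 into the lactam, and the route is rejoined at 23.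

(b) The enolate alkylation (step 5). The enolate of a β-carbamoyl ketone can expel the carbamate (retro-aza-Michael), and the hindered iodide may react slowly. The fallback avoids a free enolate and builds the chain by catalysis. It sets out from 8: TMSOTf and Et3N give the bis-silyl 2-silyloxydiene F4. Tsuji allylation with allyl methyl carbonate, Pd2(dba)3 and dppe (zerovalent palladium) on the convex face gives the C9-allyl enone F5 after mild acidic work-up. Cross-metathesis with allyl chloride using second-generation Grubbs catalyst gives the (E)-4-chlorobut-2-enyl enone F6. Chemoselective diimide reduction (2-nitrobenzenesulfonyl hydrazide, Et3N) of the isolated alkene brings the route back at 10.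

(c) The C12 epimerisation (step 13). DBU may trigger E1cB loss of the β-acyloxy group instead of simple enolisation, and the position of the equilibrium is assumed from the natural product. The fallback uses acid and an elimination–readdition pathway instead of base enolisation. It sets out from 23: CSA in toluene at 80 °C opens lactone D by retro-oxa-Michael reaction to the nine-membered enone acid F7, which recloses by oxa-Michael addition under thermodynamic control, and the route comes back at 24.

## Further compounds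

F1 | step 12 | N-Boc 9a-acetoxy nine-membered keto carbamate (C1 ketone, C9a–OAc, both C9a epimers) | CC[C@H]1[C@@H]2OC(=O)[C@@H](C)[C@@H]2C(=O)C[C@@H]([C@@H]3C[C@H](C)C(=O)O3)N(C(=O)OC(C)(C)C)C(OC(C)=O)[C@H]1CCCCCl
F2 | step 12 | nine-membered cyclic imine (C9a=N4) with pendant 4-chlorobutyl chain | CC[C@H]1[C@@H]2OC(=O)[C@@H](C)[C@@H]2C(=O)C[C@@H]([C@@H]3C[C@H](C)C(=O)O3)N=C[C@H]1CCCCCl
F3 | step 12 | nine-membered keto iminium chloride (ring A closed) | CC[C@H]1[C@@H]2OC(=O)[C@@H](C)[C@@H]2C(=O)C[C@@H]([C@@H]3C[C@H](C)C(=O)O3)[N+]4=C[C@H]1CCCC4.[Cl-]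
F4 | step 5 | bis-trimethylsilyl 2-silyloxydiene of 8 (C9=C10(OSiMe3)–C11=C12, C1–OSiMe3) | C[Si](C)(C)OC1=C[C@H]2N(C(=O)OC(C)(C)C)[C@H]([C@@H]3C[C@H](C)C(=O)O3)C[C@@]2(O[Si](C)(C)C)C=C1
F5 | step 5 | C9-allyl enone (allyl trans to N) | O=C1C=C[C@]2(O)C[C@@H]([C@@H]3C[C@H](C)C(=O)O3)N(C(=O)OC(C)(C)C)[C@@H]2[C@H]1CC=C
F6 | step 5 | C9-[(E)-4-chlorobut-2-enyl] enone | O=C1C=C[C@]2(O)C[C@@H]([C@@H]3C[C@H](C)C(=O)O3)N(C(=O)OC(C)(C)C)[C@@H]2[C@H]1C/C=C/CCl
F7 | step 13 | nine-membered enone acid (C11=C12 enone, free C14 carboxylic acid) | CC[C@H]1C=C([C@H](C)C(=O)O)C(=O)C[C@@H]([C@@H]2C[C@H](C)C(=O)O2)N2CCCC[C@@H]1C2=O
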